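**Retrosynthetic overview** (germacranolide numbering throughout)

1. The C-8 methacrylate is put on last. Before that, the ten-membered carbocycle is closed by ring-closing metathesis at the (Z)-trisubstituted C-4=C-5 alkene (isopropenyl-furanone onto a lactone vinyl group).
2. The cis-fused α-methylene-γ-butyrolactone is cut at its C–O bond and at C-7–C-8: indium Barbier allylation of a furanone aldehyde with an (S)-but-3-ene-1,2-diol-derived 2-(bromomethyl)acrylate.
3. Key disconnection: the bond between the furanone ring oxygen and the quaternary carbon C-10. The furanone arises from an acyclic α,β-epoxy β-diketone by 5-exo opening of a Sharpless-derived cis-epoxide by the diketone enol oxygen, with acetylation of the freed C-9 hydroxyl in the same flask.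
4. Enabling feature: the furanone ring oxygen on the methyl-bearing quaternary carbon C-10 and the acetoxy oxygen on the neighbouring C-9 are anti-disposed vicinal C–O bonds next to the ring ketone C-1, and the ring oxygen is the enol oxygen of a C-1/C-3 1,3-dicarbonyl. This is the retron of an epoxy ketone opened at its α-carbon by an internal enol oxygen.
5. Order of ring formation: furanone (step 8), butyrolactone (step 18), ten-membered carbocycle (step 20).

Key step: step 8

Remark: C-1 is the ring ketone, C-2=C-3 the enol ether, C-6 the lactone carbinol, C-8 the methacrylate carbinol, C-9 the acetate carbinol, C-10 the quaternary carbon, C-11 to C-13 the methylene-lactone carbons; all numbered starting materials are taken to be commercial.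

**Step 1**
Reactants: 1 (tert-butyldimethylsilyloxy)acetaldehyde; 2 ethyl 2-[bis(2,2,2-trifluoroethoxy)phosphoryl]propanoate
Product: 4 ethyl (2Z)-4-{[tert-butyl(dimethyl)silyl]oxy}-2-methylbut-2-enoate, via potassium phosphonate carbanion 3 (not isolated)
Conditions: KN(SiMe3)2, 18-crown-6, THF, −78 °C
Reagents that add atoms: none
Why: Still–Gennari olefination: the electron-poor phosphonate under dissociating conditions should give the kinetic (Z)-enoate, placing the ester carbon cis to the silyloxymethyl group as the later cis-epoxide requires.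

**Step 2**
Reactants: 4 ethyl (2Z)-4-{[tert-butyl(dimethyl)silyl]oxy}-2-methylbut-2-enoate
Product: 5 (2Z)-4-{[tert-butyl(dimethyl)silyl]oxy}-2-methylbut-2-en-1-ol
Conditions: iBu2AlH (2.2 equiv), CH2Cl2, −78 °C; aq. KNaC4H4O6 work-up
Reagents that add atoms: none
Why: 1,2-reduction of the conjugated ester by the aluminium hydride should give the allylic alcohol without touching the silyl ether or the alkene geometry.

**Step 3**
Reactants: 5 (2Z)-4-{[tert-butyl(dimethyl)silyl]oxy}-2-methylbut-2-en-1-ol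
Product: 6 [(2R,3S)-3-({[tert-butyl(dimethyl)silyl]oxy}methyl)-2-methyloxiran-2-yl]methanol
Conditions: Ti(OiPr)4 (10 mol%), D-(−)-diethyl tartrate (12 mol%), t-BuOOH, 4 Å MS, CH2Cl2, −20 °C
Reagents that add atoms: tert-butyl hydroperoxide, CC(C)(C)OO
Why: Sharpless asymmetric epoxidation: the D-tartrate ligand delivers oxygen to one face of the (Z)-allylic alcohol (reagent control) and sets both epoxide carbons, the cis relationship coming from the alkene.

**Step 4**
Reactants: 6 [(2R,3S)-3-({[tert-butyl(dimethyl)silyl]oxy}methyl)-2-methyloxiran-2-yl]methanol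
Product: 7 (2S,3S)-3-({[tert-butyl(dimethyl)silyl]oxy}methyl)-2-methyloxirane-2-carbaldehyde
Conditions: Dess–Martin periodinane, CH2Cl2, 0 °C to rt
Reagents that add atoms: none
Why: Dess–Martin oxidation of the primary epoxy alcohol; the α-carbon is quaternary, so it cannot epimerise.

**Step 5**
Reactants: 8 3-hydroxy-3-methylbutan-2-one
Product: 9 3-methyl-3-[(triethylsilyl)oxy]butan-2-one
Conditions: Et3SiOTf, 2,6-lutidine, CH2Cl2, 0 °C
Reagents that add atoms: triethylsilyl trifluoromethanesulfonate, CC[Si](CC)(CC)OS(=O)(=O)C(F)(F)F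
Why: Silylation of the tertiary alcohol with a silyl triflate; the silyloxy-isopropyl group is a temporary mask for the isopropenyl group that is neither enolisable nor a Michael acceptor.

**Step 6**
Reactants: 9 3-methyl-3-[(triethylsilyl)oxy]butan-2-one; 7 (2S,3S)-3-({[tert-butyl(dimethyl)silyl]oxy}methyl)-2-methyloxirane-2-carbaldehyde
Product: 11 5-hydroxy-5-[(2R,3S)-3-({[tert-butyl(dimethyl)silyl]oxy}methyl)-2-methyloxiran-2-yl]-2-methyl-2-[(triethylsilyl)oxy]pentan-3-one (both carbinol epimers), via lithium enolate 10 (not isolated)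
Conditions: LiN(iPr)2, THF, −78 °C; then 7; aq. NH4Cl
Reagents that add atoms: none
Why: Aldol addition of the only possible (methyl-side) lithium enolate to the aldehyde; the new carbinol centre forms as a mixture that the next step erases.

**Step 7**
Reactants: 11 aldol adduct
Product: 12 1-[(2S,3S)-3-({[tert-butyl(dimethyl)silyl]oxy}methyl)-2-methyloxiran-2-yl]-4-methyl-4-[(triethylsilyl)oxy]pentane-1,3-dione (largely enolised)
Conditions: Dess–Martin periodinane, CH2Cl2, 0 °C
Reagents that add atoms: none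
Why: Dess–Martin oxidation of a β-hydroxy ketone to the β-diketone, the standard entry to furanone precursors.

**Step 8**
Reactants: 12 epoxy β-diketone
Product: 14 (1S)-2-{[tert-butyl(dimethyl)silyl]oxy}-1-[(2R)-2-methyl-3-oxo-5-{2-[(triethylsilyl)oxy]propan-2-yl}-2,3-dihydrofuran-2-yl]ethyl acetate, via furanone alcohol 13 (not isolated)
Conditions: DBU (0.2 equiv), MeCN, 40 °C; then Ac2O, pyridine, DMAP (cat.), 0 °C
Reagents that add atoms: acetic anhydride, CC(=O)OC(C)=O
Why: Proposed new method: the amidine base turns the β-diketone into its enolate, whose oxygen on the carbonyl remote from the epoxide attacks the quaternary epoxide carbon from the back (SN2, inversion), and the resulting secondary alkoxide is protonated by the next diketone molecule and then acetylated in the same flask. The closest known reactions are the base-induced cyclisation of γ-halo-β-diketones to 3(2H)-furanones and the 5-exo opening of epoxides by enol oxygens of 1,3-dicarbonyl compounds. The furanone ring closes in the 5-exo-tet mode; the new quaternary stereocentre C-10 comes from stereospecific inversion of the Sharpless-derived epoxide carbon, and C-9 is the other epoxide carbon, carried through unchanged. The step needs exo over 6-endo opening and O- over C-alkylation: the planar enolate can reach the backside of the quaternary carbon but not that of the epoxide CH, and C-attack would give a three- or four-membered ring. Both carbons flanking the diketone are fully substituted, so only one enolate can form, and the masked isopropenyl group offers no Michael acceptor. Catalytic base with a non-chelating cation leaves the enolate free to adopt the conformer needed for closure and keeps the product as the neutral alcohol, which should suppress retro-aldol loss of the new carbinol before acetylation.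

**Step 9**
Reactants: 14 furanone acetate
Product: 15 (1S)-2-hydroxy-1-[(2R)-5-(2-hydroxypropan-2-yl)-2-methyl-3-oxo-2,3-dihydrofuran-2-yl]ethyl acetate
Conditions: HF·pyridine, pyridine, THF, 0 °C to rt
Reagents that add atoms: none
Why: Fluoride-mediated cleavage of both silyl ethers under weakly acidic conditions, which should leave the acetate in place and keep acyl migration to the primary hydroxyl slow.

**Step 10**
Reactants: 15 diol
Product: 16 (1R)-1-[(2R)-5-(2-hydroxypropan-2-yl)-2-methyl-3-oxo-2,3-dihydrofuran-2-yl]-2-oxoethyl acetate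
Conditions: Dess–Martin periodinane, CH2Cl2, 0 °C; used crude
Reagents that add atoms: none
Why: Dess–Martin oxidation of the primary alcohol only, since the tertiary alcohol cannot be oxidised.

**Step 11**
Reactants: 17 (2S)-but-3-ene-1,2-diol
Product: 18 (4S)-4-ethenyl-2-(4-methoxyphenyl)-1,3-dioxolane (both acetal epimers)
Conditions: 4-MeOC6H4CH(OMe)2, camphorsulfonic acid (cat.), CH2Cl2, rt
Reagents that add atoms: 4-methoxybenzaldehyde dimethyl acetal, COC(OC)c1ccc(OC)cc1
Why: Acid-catalysed transacetalisation of the 1,2-diol; the stereocentre (the future C-6) comes from the chiral pool.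

**Step 12**
Reactants: 18 arylidene acetal
Product: 19 (2S)-2-[(4-methoxyphenyl)methoxy]but-3-en-1-ol
Conditions: iBu2AlH, CH2Cl2, −78 to 0 °C
Reagents that add atoms: none
Why: Regioselective reductive opening of the arylidene acetal: aluminium binds the less hindered primary oxygen, which becomes the free hydroxyl, so the PMB group stays on the secondary oxygen.

**Step 13**
Reactants: 19 primary alcohol
Product: 20 (2S)-2-[(4-methoxyphenyl)methoxy]but-3-enal
Conditions: Dess–Martin periodinane, CH2Cl2, 0 °C; used at once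
Reagents that add atoms: none
Why: Dess–Martin oxidation without base, so that the α-alkoxy β,γ-unsaturated aldehyde is not enolised.

**Step 14**
Reactants: 21 methyl propiolate; 20 (2S)-2-[(4-methoxyphenyl)methoxy]but-3-enal
Product: 23 methyl (4S)-3-hydroxy-4-[(4-methoxyphenyl)methoxy]-2-methylidenehex-5-enoate (both carbinol epimers), via vinylalane 22 (not isolated)
Conditions: iBu2AlH, N-methylmorpholine N-oxide, THF, 0 °C; then 20, 0 °C to rt
Reagents that add atoms: none
Why: Hydroalumination of the propiolate gives the α-(methoxycarbonyl)vinylalane, which adds 1,2 to the aldehyde to give the Morita–Baylis–Hillman-type adduct without an amine base; the carbinol centre is removed in the next step.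

**Step 15**
Reactants: 23 Baylis–Hillman-type alcohol
Product: 24 methyl (2Z,4S)-2-(bromomethyl)-4-[(4-methoxyphenyl)methoxy]hexa-2,5-dienoate
Conditions: N-bromosuccinimide, Me2S, CH2Cl2, 0 °C to rt
Reagents that add atoms: N-bromosuccinimide, O=C1CCC(=O)N1Br
Why: Corey–Kim-type activation of the hydroxyl and SN2′ attack of bromide transpose the allylic system and should give the (Z)-2-(bromomethyl)enoate.

**Step 16**
Reactants: 16 furanone aldehyde; 24 allylic bromide
Product: 25 methyl (3R,4S)-3-{(1S,2S)-2-acetoxy-1-hydroxy-2-[(2R)-5-(2-hydroxypropan-2-yl)-2-methyl-3-oxo-2,3-dihydrofuran-2-yl]ethyl}-4-[(4-methoxyphenyl)methoxy]-2-methylidenehex-5-enoate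
Conditions: In powder, THF/H2O (3:1), rt
Reagents that add atoms: none
Why: Indium-mediated Barbier allylation at the γ-carbon through a Zimmerman–Traxler chair: the (Z)-allylindium should give the C-7/C-8 syn adduct, the aldehyde should react on its Felkin–Anh face (anti to the acetoxy group), and the allyl face should be set by C-6 (its C–H eclipsing the alkene, the PMB-oxy group turned to indium).

**Step 17**
Reactants: 25 Barbier adduct
Product: 26 methyl (3S,4S)-3-{(1S,2S)-2-acetoxy-1-{[tert-butyl(dimethyl)silyl]oxy}-2-[(2R)-5-(2-hydroxypropan-2-yl)-2-methyl-3-oxo-2,3-dihydrofuran-2-yl]ethyl}-4-[(4-methoxyphenyl)methoxy]-2-methylidenehex-5-enoate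
Conditions: t-BuMe2SiOTf (1.1 equiv), 2,6-lutidine, CH2Cl2, −78 °C
Reagents that add atoms: tert-butyldimethylsilyl trifluoromethanesulfonate, CC(C)(C)[Si](C)(C)OS(=O)(=O)C(F)(F)F
Why: Silylation of the secondary C-8 hydroxyl, which should react far faster than the tertiary one at −78 °C; this blocks lactonisation onto C-8 and keeps a methacrylate out of the metathesis step.

**Step 18**
Reactants: 26 silyl ether
Product: 28 (1S,2S)-2-{[tert-butyl(dimethyl)silyl]oxy}-2-[(2S,3S)-2-ethenyl-4-methylidene-5-oxooxolan-3-yl]-1-[(2R)-5-(2-hydroxypropan-2-yl)-2-methyl-3-oxo-2,3-dihydrofuran-2-yl]ethyl acetate, via hydroxy ester 27 (not isolated)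
Conditions: DDQ, CH2Cl2/pH 7 buffer, 0 °C; then PPTS (cat.), toluene, 50 °C
Reagents that add atoms: none
Why: Oxidative PMB cleavage frees the C-6 hydroxyl, which lactonises onto the acrylate ester under mild acid; with C-8 silylated only the 6,12-lactone can form, and its cis fusion follows from the centres set in step 16.

**Step 19**
Reactants: 28 hydroxy lactone
Product: 29 (1S,2S)-2-{[tert-butyl(dimethyl)silyl]oxy}-2-[(2S,3S)-2-ethenyl-4-methylidene-5-oxooxolan-3-yl]-1-[(2R)-2-methyl-3-oxo-5-(prop-1-en-2-yl)-2,3-dihydrofuran-2-yl]ethyl acetate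
Conditions: Burgess reagent (MeO2CN–SO2NEt3 inner salt), THF, 50 °C
Reagents that add atoms: none
Why: Burgess dehydration (syn-elimination of the sulfamate ester) of the only free, tertiary alcohol; only methyl hydrogens are available, so the isopropenyl group is the sole possible alkene.

**Step 20**
Reactants: 29 diene
Product: 30 (4Z,6S,7S,8S,9S,10R)-9-acetoxy-8-{[tert-butyl(dimethyl)silyl]oxy}-1-oxo-3,10-epoxygermacra-2,4,11(13)-trien-12,6-olide
Conditions: second-generation Hoveyda–Grubbs catalyst RuCl2(H2IMes)(=CH-C6H4-2-OiPr) (15 mol%), toluene (0.001 M), 90 °C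
Reagents that add atoms: none
Why: Ring-closing metathesis of the vinyl group onto the isopropenyl-furanone with loss of ethene, a closure with close precedent in nine-membered furanone-bridged lactones; the bridged ring should only accommodate the (Z)-alkene, and the acrylate-type methylene is a poor metathesis partner.

**Step 21**
Reactants: 30 silyl ether
Product: 31 (4Z,6S,7R,8S,9S,10R)-9-acetoxy-8-hydroxy-1-oxo-3,10-epoxygermacra-2,4,11(13)-trien-12,6-olide
Conditions: HF·pyridine, THF, 0 °C to rt
Reagents that add atoms: none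
Why: Fluoride cleavage of the secondary silyl ether under weakly acidic conditions that spare the acetate and the methylene lactone (the C-7 descriptor changes by priority only).

**Step 22**
Reactants: 31 C-8 alcohol
Product: 32 (4Z,6S,7S,8S,9S,10R)-9-acetoxy-8-(2-methylprop-2-enoyloxy)-1-oxo-3,10-epoxygermacra-2,4,11(13)-trien-12,6-olide (target)
Conditions: methacrylic anhydride, Et3N, DMAP (cat.), CH2Cl2, 0 °C
Reagents that add atoms: methacrylic anhydride, C=C(C)C(=O)OC(=O)C(C)=C
Why: DMAP-catalysed acylation of the only free hydroxyl, with retention at C-8.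

**Compound list**

1 | (tert-butyldimethylsilyloxy)acetaldehyde | O=CCO[Si](C)(C)C(C)(C)C | starting material
2 | ethyl 2-[bis(2,2,2-trifluoroethoxy)phosphoryl]propanoate | CCOC(=O)C(C)P(=O)(OCC(F)(F)F)OCC(F)(F)F | starting material
3 | potassium salt of the α-carbanion of 2 | [K+].CCOC(=O)[C-](C)P(=O)(OCC(F)(F)F)OCC(F)(F)F | intermediate
4 | ethyl (2Z)-4-{[tert-butyl(dimethyl)silyl]oxy}-2-methylbut-2-enoate | CCOC(=O)/C(C)=C\CO[Si](C)(C)C(C)(C)C | intermediate
5 | (2Z)-4-{[tert-butyl(dimethyl)silyl]oxy}-2-methylbut-2-en-1-ol | OC/C(C)=C\CO[Si](C)(C)C(C)(C)C | intermediate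
6 | [(2R,3S)-3-({[tert-butyl(dimethyl)silyl]oxy}methyl)-2-methyloxiran-2-yl]methanol | OC[C@@]1(C)O[C@H]1CO[Si](C)(C)C(C)(C)C | intermediate
7 | (2S,3S)-3-({[tert-butyl(dimethyl)silyl]oxy}methyl)-2-methyloxirane-2-carbaldehyde | O=C[C@@]1(C)O[C@H]1CO[Si](C)(C)C(C)(C)C | intermediate
8 | 3-hydroxy-3-methylbutan-2-one | CC(=O)C(C)(C)O | starting material
9 | 3-methyl-3-[(triethylsilyl)oxy]butan-2-one | CC(=O)C(C)(C)O[Si](CC)(CC)CC | intermediate
10 | lithium 3-methyl-3-[(triethylsilyl)oxy]but-1-en-2-olate | [Li]OC(=C)C(C)(C)O[Si](CC)(CC)CC | intermediate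
11 | 5-hydroxy-5-[(2R,3S)-3-({[tert-butyl(dimethyl)silyl]oxy}methyl)-2-methyloxiran-2-yl]-2-methyl-2-[(triethylsilyl)oxy]pentan-3-one (both carbinol epimers) | CC[Si](CC)(CC)OC(C)(C)C(=O)CC(O)[C@@]1(C)O[C@H]1CO[Si](C)(C)C(C)(C)C | intermediate
12 | 1-[(2S,3S)-3-({[tert-butyl(dimethyl)silyl]oxy}methyl)-2-methyloxiran-2-yl]-4-methyl-4-[(triethylsilyl)oxy]pentane-1,3-dione | CC[Si](CC)(CC)OC(C)(C)C(=O)CC(=O)[C@@]1(C)O[C@H]1CO[Si](C)(C)C(C)(C)C | intermediate
13 | (2R)-2-[(1S)-2-{[tert-butyl(dimethyl)silyl]oxy}-1-hydroxyethyl]-2-methyl-5-{2-[(triethylsilyl)oxy]propan-2-yl}furan-3(2H)-one | CC[Si](CC)(CC)OC(C)(C)C1=CC(=O)[C@](C)(O1)[C@@H](O)CO[Si](C)(C)C(C)(C)C | intermediate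
14 | (1S)-2-{[tert-butyl(dimethyl)silyl]oxy}-1-[(2R)-2-methyl-3-oxo-5-{2-[(triethylsilyl)oxy]propan-2-yl}-2,3-dihydrofuran-2-yl]ethyl acetate | CC[Si](CC)(CC)OC(C)(C)C1=CC(=O)[C@](C)(O1)[C@@H](OC(C)=O)CO[Si](C)(C)C(C)(C)C | intermediate
15 | (1S)-2-hydroxy-1-[(2R)-5-(2-hydroxypropan-2-yl)-2-methyl-3-oxo-2,3-dihydrofuran-2-yl]ethyl acetate | CC(C)(O)C1=CC(=O)[C@](C)(O1)[C@@H](OC(C)=O)CO | intermediate
16 | (1R)-1-[(2R)-5-(2-hydroxypropan-2-yl)-2-methyl-3-oxo-2,3-dihydrofuran-2-yl]-2-oxoethyl acetate | CC(C)(O)C1=CC(=O)[C@](C)(O1)[C@@H](OC(C)=O)C=O | intermediate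
17 | (2S)-but-3-ene-1,2-diol | OC[C@@H](O)C=C | starting material
18 | (4S)-4-ethenyl-2-(4-methoxyphenyl)-1,3-dioxolane (both acetal epimers) | C=C[C@H]1COC(O1)c1ccc(OC)cc1 | intermediate
19 | (2S)-2-[(4-methoxyphenyl)methoxy]but-3-en-1-ol | C=C[C@H](OCc1ccc(OC)cc1)CO | intermediate
20 | (2S)-2-[(4-methoxyphenyl)methoxy]but-3-enal | C=C[C@H](OCc1ccc(OC)cc1)C=O | intermediate
21 | methyl propiolate | C#CC(=O)OC | starting material
22 | methyl 2-[bis(2-methylpropyl)alumanyl]prop-2-enoate | COC(=O)C(=C)[Al](CC(C)C)CC(C)C | intermediate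
23 | methyl (4S)-3-hydroxy-4-[(4-methoxyphenyl)methoxy]-2-methylidenehex-5-enoate (both carbinol epimers) | C=C[C@H](OCc1ccc(OC)cc1)C(O)C(=C)C(=O)OC | intermediate
24 | methyl (2Z,4S)-2-(bromomethyl)-4-[(4-methoxyphenyl)methoxy]hexa-2,5-dienoate | C=C[C@H](OCc1ccc(OC)cc1)/C=C(\CBr)C(=O)OC | intermediate
25 | methyl (3R,4S)-3-{(1S,2S)-2-acetoxy-1-hydroxy-2-[(2R)-5-(2-hydroxypropan-2-yl)-2-methyl-3-oxo-2,3-dihydrofuran-2-yl]ethyl}-4-[(4-methoxyphenyl)methoxy]-2-methylidenehex-5-enoate | CC(C)(O)C1=CC(=O)[C@](C)(O1)[C@@H](OC(C)=O)[C@@H](O)[C@@H](C(=C)C(=O)OC)[C@@H](OCc1ccc(OC)cc1)C=C | intermediate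
26 | methyl (3S,4S)-3-{(1S,2S)-2-acetoxy-1-{[tert-butyl(dimethyl)silyl]oxy}-2-[(2R)-5-(2-hydroxypropan-2-yl)-2-methyl-3-oxo-2,3-dihydrofuran-2-yl]ethyl}-4-[(4-methoxyphenyl)methoxy]-2-methylidenehex-5-enoate | CC(C)(O)C1=CC(=O)[C@](C)(O1)[C@@H](OC(C)=O)[C@@H](O[Si](C)(C)C(C)(C)C)[C@@H](C(=C)C(=O)OC)[C@@H](OCc1ccc(OC)cc1)C=C | intermediate
27 | methyl (3S,4S)-3-{(1S,2S)-2-acetoxy-1-{[tert-butyl(dimethyl)silyl]oxy}-2-[(2R)-5-(2-hydroxypropan-2-yl)-2-methyl-3-oxo-2,3-dihydrofuran-2-yl]ethyl}-4-hydroxy-2-methylidenehex-5-enoate | CC(C)(O)C1=CC(=O)[C@](C)(O1)[C@@H](OC(C)=O)[C@@H](O[Si](C)(C)C(C)(C)C)[C@@H](C(=C)C(=O)OC)[C@@H](O)C=C | intermediate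
28 | (1S,2S)-2-{[tert-butyl(dimethyl)silyl]oxy}-2-[(2S,3S)-2-ethenyl-4-methylidene-5-oxooxolan-3-yl]-1-[(2R)-5-(2-hydroxypropan-2-yl)-2-methyl-3-oxo-2,3-dihydrofuran-2-yl]ethyl acetate | CC(C)(O)C1=CC(=O)[C@](C)(O1)[C@@H](OC(C)=O)[C@@H](O[Si](C)(C)C(C)(C)C)[C@H]1C(=C)C(=O)O[C@H]1C=C | intermediate
29 | (1S,2S)-2-{[tert-butyl(dimethyl)silyl]oxy}-2-[(2S,3S)-2-ethenyl-4-methylidene-5-oxooxolan-3-yl]-1-[(2R)-2-methyl-3-oxo-5-(prop-1-en-2-yl)-2,3-dihydrofuran-2-yl]ethyl acetate | C=C(C)C1=CC(=O)[C@](C)(O1)[C@@H](OC(C)=O)[C@@H](O[Si](C)(C)C(C)(C)C)[C@H]1C(=C)C(=O)O[C@H]1C=C | intermediate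
30 | (4Z,6S,7S,8S,9S,10R)-9-acetoxy-8-{[tert-butyl(dimethyl)silyl]oxy}-1-oxo-3,10-epoxygermacra-2,4,11(13)-trien-12,6-olide | CC(C)(C)[Si](C)(C)O[C@H]1[C@H]2C(=C)C(=O)O[C@H]2/C=C(/C)C2=CC(=O)[C@](C)(O2)[C@H]1OC(C)=O | intermediate
31 | (4Z,6S,7R,8S,9S,10R)-9-acetoxy-8-hydroxy-1-oxo-3,10-epoxygermacra-2,4,11(13)-trien-12,6-olide | O[C@H]1[C@H]2C(=C)C(=O)O[C@H]2/C=C(/C)C2=CC(=O)[C@](C)(O2)[C@H]1OC(C)=O | intermediate
32 | (4Z,6S,7S,8S,9S,10R)-9-acetoxy-8-(2-methylprop-2-enoyloxy)-1-oxo-3,10-epoxygermacra-2,4,11(13)-trien-12,6-olide | C=C(C)C(=O)O[C@H]1[C@H]2C(=C)C(=O)O[C@H]2/C=C(/C)C2=CC(=O)[C@](C)(O2)[C@H]1OC(C)=O | target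

**Step count and risks**

Total: 22 steps. Longest linear sequence: 16 steps (steps 1–4, 6–10, 16–22).

Steps most likely to fail:

1. Step 8 (the proposed method). The enolate may open the epoxide at the CH carbon (6-endo). The epoxide may ionise before ring closure, which would erode the stereospecific inversion at the quaternary carbon. The product alkoxide may undergo retro-aldol cleavage before it is acetylated. The fallback makes the same O–C bond at the alcohol oxidation level by the well-established acid-catalysed 5-exo cyclisation of a 4,5-epoxy alcohol. It sets out from aldol adduct 11: the secondary hydroxyl is silylated (Et3SiOTf, 2,6-lutidine) to the bis(triethylsilyl) ether F1, and the ketone is reduced (NaBH4, MeOH, 0 °C) to the epimeric alcohols F2. Camphorsulfonic acid (cat., CH2Cl2, 0 °C) should then close the tetrahydrofuran by attack of this hydroxyl on the tertiary epoxide carbon with inversion, giving the tetrahydrofuran alcohol F3, which is acetylated (Ac2O, pyridine) to the acetate F4. Selective methanolysis of the secondary triethylsilyl ether (PPTS, MeOH, 0 °C) should give the ring alcohol F5 and Dess–Martin oxidation the dihydrofuran-3(2H)-one F6. Dehydrogenation with 2-iodoxybenzoic acid (DMSO, 65 °C) should then introduce the enol-ether double bond and return to the route at 14.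

2. Step 16. The stereocontrol elements of the two chiral partners may be mismatched, which would give mixtures at C-7 and C-8, and the new hydroxyl may lactonise onto the ester before it is silylated.

3. Step 20. Ring strain in the cis-fused bicyclic diene may divert the ruthenium alkylidene into oligomerisation by cross-metathesis, or the catalyst may stall at the 1,1-disubstituted dienone alkene. The fallback inverts the order of the two ring closures so that metathesis runs on the conformationally free chain, and sets out from 26. Burgess dehydration should give the isopropenyl triene F7, and ring-closing metathesis (same catalyst, toluene, high dilution) the ten-membered carbocycle F8 with the PMB ether and the methyl ester still in place. DDQ followed by PPTS should then close the lactone across the ring (the freed C-6 hydroxyl and the ester are cis-disposed) and return to the route at 30.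

**Further compounds**

F1 | step 8 | 5-[(2S,3S)-3-({[tert-butyl(dimethyl)silyl]oxy}methyl)-2-methyloxiran-2-yl]-2-methyl-2,5-bis[(triethylsilyl)oxy]pentan-3-one (both epimers) | CC[Si](CC)(CC)OC(C)(C)C(=O)CC(O[Si](CC)(CC)CC)[C@@]1(C)O[C@H]1CO[Si](C)(C)C(C)(C)C
F2 | step 8 | 5-[(2S,3S)-3-({[tert-butyl(dimethyl)silyl]oxy}methyl)-2-methyloxiran-2-yl]-2-methyl-2,5-bis[(triethylsilyl)oxy]pentan-3-ol (epimers) | CC[Si](CC)(CC)OC(C)(C)C(O)CC(O[Si](CC)(CC)CC)[C@@]1(C)O[C@H]1CO[Si](C)(C)C(C)(C)C
F3 | step 8 | (1S)-2-{[tert-butyl(dimethyl)silyl]oxy}-1-[(2R)-2-methyl-3-[(triethylsilyl)oxy]-5-{2-[(triethylsilyl)oxy]propan-2-yl}oxolan-2-yl]ethanol (ring epimers) | CC[Si](CC)(CC)OC(C)(C)C1CC(O[Si](CC)(CC)CC)[C@](C)(O1)[C@@H](O)CO[Si](C)(C)C(C)(C)C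
F4 | step 8 | acetate of F3 | CC[Si](CC)(CC)OC(C)(C)C1CC(O[Si](CC)(CC)CC)[C@](C)(O1)[C@@H](OC(C)=O)CO[Si](C)(C)C(C)(C)C
F5 | step 8 | (1S)-2-{[tert-butyl(dimethyl)silyl]oxy}-1-[(2S)-3-hydroxy-2-methyl-5-{2-[(triethylsilyl)oxy]propan-2-yl}oxolan-2-yl]ethyl acetate (ring epimers) | CC[Si](CC)(CC)OC(C)(C)C1CC(O)[C@](C)(O1)[C@@H](OC(C)=O)CO[Si](C)(C)C(C)(C)C
F6 | step 8 | (1S)-2-{[tert-butyl(dimethyl)silyl]oxy}-1-[(2R)-2-methyl-3-oxo-5-{2-[(triethylsilyl)oxy]propan-2-yl}oxolan-2-yl]ethyl acetate (ring epimers) | CC[Si](CC)(CC)OC(C)(C)C1CC(=O)[C@](C)(O1)[C@@H](OC(C)=O)CO[Si](C)(C)C(C)(C)C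
F7 | step 20 | isopropenyl analogue of 26 (tertiary alcohol dehydrated) | C=C(C)C1=CC(=O)[C@](C)(O1)[C@@H](OC(C)=O)[C@@H](O[Si](C)(C)C(C)(C)C)[C@@H](C(=C)C(=O)OC)[C@@H](OCc1ccc(OC)cc1)C=C
F8 | step 20 | ten-membered carbocycle from F7 with C-6 PMB ether and open methyl acrylate | COC(=O)C(=C)[C@H]1[C@@H](OCc2ccc(OC)cc2)/C=C(/C)C2=CC(=O)[C@](C)(O2)[C@@H](OC(C)=O)[C@H]1O[Si](C)(C)C(C)(C)C
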